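**Retrosynthetic overview**
- Feature: each furan ring is bound through C2 to an unbranched saturated tether that ends at a C≡C–C≡C unit. The tether is (CH2)11 on the acyl side and (CH2)4 on the alkoxy side. Both are cut at the CH2–CH2 bond between the second and third carbon counted from furan C2.
- The two cuts release the same 2-(furan-2-yl)ethyl piece twice (as the N-hydroxyphthalimide ester of 3-(furan-2-yl)propanoic acid) and one furan-free diyne–ester–diyne diacid. One nickel-electrocatalytic doubly decarboxylative coupling makes both bonds in the last step.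
- The core diacid is opened at its inner ester C–O bond, and each diyne at its central sp–sp bond (Cadiot–Chodkiewicz). The outer acids are masked as tert-butyl esters.
- No ring is formed. Both furans are bought within the C7 acid and enter only after all brominating and acidic steps are over.

Key step: step 11

Remark: the target has no stereocentre and no stereodefined double bond, so no stereocontrol is needed. All conjugated diynes are kept cold, dark and in solution, because crystalline diynes can polymerise topochemically. Dodec-11-ynoic acid is taken as a catalogue compound.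

**Step 1**
Reactants: 1 dodec-11-ynoic acid
Product: 2 tert-butyl dodec-11-ynoate
Conditions: Cl3CC(=NH)Ot-Bu (2 equiv), BF3·OEt2 (cat.), CH2Cl2/cyclohexane, 0 °C → rt
Reagents that add atoms: tert-butyl 2,2,2-trichloroacetimidate, CC(C)(C)OC(=N)C(Cl)(Cl)Cl
Why: Acid-catalysed imidate tert-butylation of a carboxylic acid transfers the tert-butyl group under mild conditions that leave the terminal alkyne untouched.

**Step 2**
Reactants: 2 tert-butyl dodec-11-ynoate
Product: 3 tert-butyl 12-bromododec-11-ynoate
Conditions: NBS (1.1 equiv), AgNO3 (10 mol%), acetone, rt, dark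
Reagents that add atoms: N-bromosuccinimide, O=C1CCC(=O)N1Br
Why: Silver-catalysed electrophilic bromination of a terminal alkyne through the silver acetylide is routine, and bromine is put on this partner because its blocked, remote carboxyl cannot bromolactonise, as a free hex-5-ynoic acid could.

**Step 3**
Reactants: 3 tert-butyl 12-bromododec-11-ynoate; 4 hex-5-ynoic acid
Product: 5 18-(tert-butoxy)-18-oxooctadeca-5,7-diynoic acid
Conditions: 4 (1.5 equiv), CuCl (10 mol%), NH2OH·HCl (cat.), 30% aq n-BuNH2, THF, 0 °C, slow addition of 3; then aq citric acid to pH 3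
Reagents that add atoms: none
Why: Cadiot–Chodkiewicz coupling of a copper acetylide with a 1-bromoalkyne tolerates free alkynoic acids as their ammonium salts, and the cross product should be easy to separate because it is the only monoacid beside a neutral dimer and a diacid dimer.

**Step 4**
Reactants: 6 pent-4-ynoic acid
Product: 7 tert-butyl pent-4-ynoate
Conditions: Cl3CC(=NH)Ot-Bu (2 equiv), BF3·OEt2 (cat.), CH2Cl2/cyclohexane, 0 °C → rt; careful concentration (volatile)
Reagents that add atoms: tert-butyl 2,2,2-trichloroacetimidate, CC(C)(C)OC(=N)C(Cl)(Cl)Cl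
Why: The same imidate tert-butylation as in step 1 masks the acid, so that it can neither lactonise onto the alkyne nor compete in the later esterification.

**Step 5**
Reactants: 8 pent-4-yn-1-ol
Product: 9 5-bromopent-4-yn-1-ol
Conditions: NBS (1.1 equiv), AgNO3 (10 mol%), acetone, rt, dark
Reagents that add atoms: N-bromosuccinimide, O=C1CCC(=O)N1Br
Why: Silver-catalysed alkyne C–H bromination proceeds in the presence of a free primary alcohol, so no protecting group is needed.

**Step 6**
Reactants: 7 tert-butyl pent-4-ynoate; 9 5-bromopent-4-yn-1-ol
Product: 10 tert-butyl 10-hydroxydeca-4,6-diynoate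
Conditions: 7 (1.3 equiv), CuCl (10 mol%), NH2OH·HCl (cat.), 30% aq n-BuNH2, Et2O, 0 °C, slow addition of 9
Reagents that add atoms: none
Why: Cadiot–Chodkiewicz coupling joins the two sp termini, the hindered tert-butyl ester resists aminolysis, and the hydroxy ester differs clearly in polarity from the diol and diester homo-dimers.

**Step 7**
Reactants: 5 18-(tert-butoxy)-18-oxooctadeca-5,7-diynoic acid; 10 tert-butyl 10-hydroxydeca-4,6-diynoate
Product: 11 18-tert-butyl 1-[10-(tert-butoxy)-10-oxodeca-4,6-diyn-1-yl] octadeca-5,7-diynedioate
Conditions: EDC·HCl (1.3 equiv), DMAP (0.2 equiv), CH2Cl2, 0 °C → rt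
Reagents that add atoms: none
Why: Steglich-type carbodiimide/DMAP esterification joins the only free acid to the only free primary alcohol under neutral conditions that do not affect diynes or tert-butyl esters.

**Step 8**
Reactants: 11 18-tert-butyl 1-[10-(tert-butoxy)-10-oxodeca-4,6-diyn-1-yl] octadeca-5,7-diynedioate
Product: 12 18-(9-carboxynona-4,6-diyn-1-yloxy)-18-oxooctadeca-11,13-diynoic acid (core diacid)
Conditions: TFA/CH2Cl2 (1:3), 0 °C → rt; toluene azeotrope
Reagents that add atoms: none
Why: Acidolysis of tert-butyl esters by alkyl–oxygen cleavage removes both outer groups and leaves the inner primary alkyl ester intact, and no acid-sensitive furan is present yet.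

**Step 9**
Reactants: 12 core diacid
Product: 13 bis(1,3-dioxoisoindolin-2-yl) ester of 12, that is 18-(1,3-dioxoisoindolin-2-yl) 1-{10-[(1,3-dioxoisoindolin-2-yl)oxy]-10-oxodeca-4,6-diyn-1-yl} octadeca-5,7-diynedioate
Conditions: N-hydroxyphthalimide (2.3 equiv), DIC (2.3 equiv), DMAP (0.2 equiv), CH2Cl2, rt, dark; short silica plug
Reagents that add atoms: N-hydroxyphthalimide, O=C1c2ccccc2C(=O)N1O
Why: Carbodiimide-mediated formation of N-acyloxyphthalimides (redox-active esters) is general for unhindered primary acids and should activate both termini alike.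

**Step 10**
Reactants: 14 3-(furan-2-yl)propanoic acid
Product: 15 1,3-dioxoisoindolin-2-yl 3-(furan-2-yl)propanoate
Conditions: N-hydroxyphthalimide (1.05 equiv), DIC (1.1 equiv), DMAP (0.1 equiv), CH2Cl2, rt
Reagents that add atoms: N-hydroxyphthalimide, O=C1c2ccccc2C(=O)N1O
Why: The same carbodiimide activation works under near-neutral conditions that the furan tolerates and can be run on a large scale, as the excess needed in step 11 demands.

**Step 11**
Reactants: 13 core bis(N-acyloxyphthalimide); 15 1,3-dioxoisoindolin-2-yl 3-(furan-2-yl)propanoate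
Product: 18 11-(furan-2-yl)undeca-4,6-diyn-1-yl 19-(furan-2-yl)nonadeca-5,7-diynoate (target), via long-arm monocapped ester 16 (not isolated), via short-arm monocapped ester 17 (not isolated)
Conditions: 15 (6 equiv, in two portions), NiCl2·6H2O (40 mol%), 2,2':6',2''-terpyridine (40 mol%), NaI (0.2 M), DMF (13 at 0.02 M), Zn anode/RVC cathode, undivided cell, constant current, about 2 F per mol of redox-active ester groups, rt, Ar, dark; aq NH4Cl work-up; SiO2 pre-washed with Et3N
Reagents that add atoms: none
Why: Low-valent terpyridine–nickel made at the cathode passes one electron to each N-acyloxyphthalimide, which collapses to phthalimide anion, CO2 and a primary alkyl radical; nickel takes up two such radicals in turn and the dialkyl trivalent nickel releases the new CH2–CH2 bond by reductive elimination. This is the known nickel-electrocatalytic doubly decarboxylative sp3–sp3 cross-coupling of two primary redox-active esters, used here at both termini of one molecule, so that 13 passes through 16 or 17 before 18 appears. No ring is closed and no stereocentre is created. The selectivity needed is cross- over homo-coupling, and since all three radicals are unhindered primary ones it is statistical: the large excess of cheap 15 and the high dilution of 13 should make a furylethyl unit the likely partner at each core terminus and keep core–core oligomers minor, while the apolar dimer of 15 is removed by chromatography. The position of the cuts helps, because the furylethyl radical, the homopropargyl radical (only 3-exo or 4-endo closure) and the remote primary radical nine CH2 groups from its diyne have no five- or six-membered cyclisation open onto a diyne or a furan. The electrolysis runs at the potential of the nickel/ester couple, well short of that needed to reduce a dialkyl diyne, and the reductive regime spares the furans that an anodic Kolbe coupling would oxidise.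

**Compound list**
1 | dodec-11-ynoic acid | C#CCCCCCCCCCC(=O)O | starting material
2 | tert-butyl dodec-11-ynoate | C#CCCCCCCCCCC(=O)OC(C)(C)C | intermediate
3 | tert-butyl 12-bromododec-11-ynoate | BrC#CCCCCCCCCCC(=O)OC(C)(C)C | intermediate
4 | hex-5-ynoic acid | C#CCCCC(=O)O | starting material
5 | 18-(tert-butoxy)-18-oxooctadeca-5,7-diynoic acid | OC(=O)CCCC#CC#CCCCCCCCCCC(=O)OC(C)(C)C | intermediate
6 | pent-4-ynoic acid | C#CCCC(=O)O | starting material
7 | tert-butyl pent-4-ynoate | C#CCCC(=O)OC(C)(C)C | intermediate
8 | pent-4-yn-1-ol | C#CCCCO | starting material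
9 | 5-bromopent-4-yn-1-ol | BrC#CCCCO | intermediate
10 | tert-butyl 10-hydroxydeca-4,6-diynoate | CC(C)(C)OC(=O)CCC#CC#CCCCO | intermediate
11 | 18-tert-butyl 1-[10-(tert-butoxy)-10-oxodeca-4,6-diyn-1-yl] octadeca-5,7-diynedioate | CC(C)(C)OC(=O)CCCCCCCCCC#CC#CCCCC(=O)OCCCC#CC#CCCC(=O)OC(C)(C)C | intermediate
12 | 18-(9-carboxynona-4,6-diyn-1-yloxy)-18-oxooctadeca-11,13-diynoic acid | OC(=O)CCCCCCCCCC#CC#CCCCC(=O)OCCCC#CC#CCCC(=O)O | intermediate
13 | bis(1,3-dioxoisoindolin-2-yl) ester of 12 | O=C(ON1C(=O)c2ccccc2C1=O)CCCCCCCCCC#CC#CCCCC(=O)OCCCC#CC#CCCC(=O)ON1C(=O)c2ccccc2C1=O | intermediate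
14 | 3-(furan-2-yl)propanoic acid | OC(=O)CCc1ccco1 | starting material
15 | 1,3-dioxoisoindolin-2-yl 3-(furan-2-yl)propanoate | O=C(CCc1ccco1)ON1C(=O)c2ccccc2C1=O | intermediate
16 | 1,3-dioxoisoindolin-2-yl 10-{[19-(furan-2-yl)nonadeca-5,7-diynoyl]oxy}deca-4,6-diynoate (long-arm monocapped ester) | O=C(CCCC#CC#CCCCCCCCCCCCc1ccco1)OCCCC#CC#CCCC(=O)ON1C(=O)c2ccccc2C1=O | intermediate
17 | 18-(1,3-dioxoisoindolin-2-yl) 1-[11-(furan-2-yl)undeca-4,6-diyn-1-yl] octadeca-5,7-diynedioate (short-arm monocapped ester) | O=C(ON1C(=O)c2ccccc2C1=O)CCCCCCCCCC#CC#CCCCC(=O)OCCCC#CC#CCCCCc1ccco1 | intermediate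
18 | 11-(furan-2-yl)undeca-4,6-diyn-1-yl 19-(furan-2-yl)nonadeca-5,7-diynoate | O=C(CCCC#CC#CCCCCCCCCCCCc1ccco1)OCCCC#CC#CCCCCc1ccco1 | target

**Total step count:** 11
**Longest linear sequence:** 7 (steps 1, 2, 3, 7, 8, 9, 11)

**Steps most likely to fail**

**Step 11.**
- Risk: tolerance of two conjugated diynes and coupling at two termini go beyond what this coupling has been asked to do.
- Low-valent nickel may be tied up by π-complexation or oxidative cyclisation with the diynes.
- Alkyl radicals may add to a diyne or be lost by hydrogen abstraction from the solvent.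
- Statistical core–core coupling may build oligomers and leave half-capped material.
- Fallback: nickel is dropped altogether and each furan is attached by alkylation of 2-lithiofuran before any diyne exists. It sets out from 4 and 9 and comes back to the route at 18.
- Furan is lithiated (n-BuLi, THF, 0 °C) and alkylated with an excess of 1,11-dibromoundecane to give 2-(11-bromoundecyl)furan F1.
- The bromide of F1 is displaced with lithium acetylide–ethylenediamine complex (LiC≡CH·H2NCH2CH2NH2) in DMSO to give 2-(tridec-12-yn-1-yl)furan F2.
- Compound 4 is brominated at the alkyne terminus with cold aqueous KOBr (Br2, KOH), a strongly basic medium in which substitution at the terminus outruns lactonisation. This gives 6-bromohex-5-ynoic acid F3.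
- Cadiot–Chodkiewicz coupling of F2 with F3 gives 19-(furan-2-yl)nonadeca-5,7-diynoic acid F4.
- In the same manner 1,4-dibromobutane gives 2-(4-bromobutyl)furan F5 and then 2-(hex-5-yn-1-yl)furan F6.
- F6 is coupled with 9 to give 11-(furan-2-yl)undeca-4,6-diyn-1-ol F7.
- EDC/DMAP esterification of F4 with F7 gives 18.
- The furan-bearing alkyne is always the terminal partner, so no furan meets a brominating agent.

**Step 3.**
- Risk: halogen–copper exchange and adventitious oxidation may lead to homo-coupling of either partner. The carboxylate of 4 may also bind copper and slow the cross-coupling.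
- Fallback: the bromoalkyne is given up in favour of an oxidative Glaser–Hay hetero-coupling of two terminal alkynes. It sets out from 2 and 4 (leaving out 3) and comes back at 5.
- Compound 2 and a fivefold excess of cheap 4 are stirred with CuCl/TMEDA under air in acetone.
- The outcome is statistical but favours the cross product with respect to 2.
- The three diynes differ in charge (neutral diester, monoacid 5, diacid), so extraction at graded pH separates them.

**Step 6.**
- Risk: homo-coupling of the two short partners, evaporative loss of volatile 7, and slow attack of the amine on the bromoalkyne may erode the supply of 10.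
- Fallback: the cross-coupling is avoided by using the hidden symmetry of the C10 chain. It sets out from 8 and 5 and comes back at 12.
- Glaser–Hay homo-coupling of 8 (CuCl, TMEDA, O2, acetone) gives deca-4,6-diyne-1,10-diol F8.
- A fourfold excess of F8 is mono-acylated with 5 (EDC·HCl, DMAP) to give 18-tert-butyl 1-(10-hydroxydeca-4,6-diyn-1-yl) octadeca-5,7-diynedioate F9, and the surplus diol is recovered.
- Oxidation of the remaining primary alcohol with TEMPO (cat.)/PhI(OAc)2 in aqueous MeCN gives 10-{[18-(tert-butoxy)-18-oxooctadeca-5,7-diynoyl]oxy}deca-4,6-diynoic acid F10.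
- TFA/CH2Cl2 then converts F10 into 12.

**Further compounds**
F1 | step 11 | 2-(11-bromoundecyl)furan | BrCCCCCCCCCCCc1ccco1
F2 | step 11 | 2-(tridec-12-yn-1-yl)furan | C#CCCCCCCCCCCCc1ccco1
F3 | step 11 | 6-bromohex-5-ynoic acid | BrC#CCCCC(=O)O
F4 | step 11 | 19-(furan-2-yl)nonadeca-5,7-diynoic acid | OC(=O)CCCC#CC#CCCCCCCCCCCCc1ccco1
F5 | step 11 | 2-(4-bromobutyl)furan | BrCCCCc1ccco1
F6 | step 11 | 2-(hex-5-yn-1-yl)furan | C#CCCCCc1ccco1
F7 | step 11 | 11-(furan-2-yl)undeca-4,6-diyn-1-ol | OCCCC#CC#CCCCCc1ccco1
F0 | step 3 | none | none
F8 | step 6 | deca-4,6-diyne-1,10-diol | OCCCC#CC#CCCCO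
F9 | step 6 | 18-tert-butyl 1-(10-hydroxydeca-4,6-diyn-1-yl) octadeca-5,7-diynedioate | CC(C)(C)OC(=O)CCCCCCCCCC#CC#CCCCC(=O)OCCCC#CC#CCCCO
F10 | step 6 | 10-{[18-(tert-butoxy)-18-oxooctadeca-5,7-diynoyl]oxy}deca-4,6-diynoic acid | CC(C)(C)OC(=O)CCCCCCCCCC#CC#CCCCC(=O)OCCCC#CC#CCCC(=O)O
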